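**Retrosynthetic overview**

1. Numbering used throughout: C1 = benzylic CH2; C2–C7 = the cyclohexane (C3 carries =CH2, C6 carries Br, C7 carries Me); C8, C9; C10/C11 = epoxide carbons; C12, C13; C14 = CH–O(acyl); C15 = CMe2Br. Enabling feature: the C14 oxygen sits γ,δ to the C10=C11 double bond that the epoxide masks (C14–C13–C12–C11=C10 is a Claisen retron), and the adjacent tertiary C15 can hold the arene carboxylate as an ester that later slides onto C14.
2. Endgame: target ⇐ Shi epoxidation of E-C10=C11 ⇐ 15-membered bromo lactone ⇐ 1,2-acyloxy shift with bromide capture at C15 (ring contraction 16 → 15) ⇐ 16-membered α-acyloxy ketone.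
3. Key disconnection C12–C13: the 16-membered ring arises by ketal exchange and Claisen rearrangement of an open-chain C10 isopropenyl carbinol whose arene carboxylate is esterified with 3,3-dimethoxy-2-methylbutan-2-ol (transient 14-membered allyl vinyl ether, two-atom ring expansion).
4. Cyclohexane: enantiospecific bromonium-ion cyclization of a (6S,7R)-bromohydrin onto an allylsilane (sets C2, C6, C7 and the exocyclic methylene); the precursor comes from (2R,3R)-epoxygeraniol, methyl acetoacetate and methyl 4-hydroxy-3-iodobenzoate.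
5. Order of ring formation: cyclohexane (step 11) → 16-membered ring closed at C12–C13 (step 17) → 15-membered macrolactone by ring contraction (step 19) → epoxide (step 20).

Key step: step 17

Remark: the C10 carbinol centre of 26 is erased in step 17; it is nevertheless set (10R) so that every intermediate is one stereoisomer. Geraniol, D-(−)-diethyl tartrate, both enantiomers of the fructose-derived epoxidation ketone, methyl 4-hydroxy-3-iodobenzoate and 3-hydroxy-3-methylbutan-2-one are assumed to be commercial.

**Route**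

Step 1
Reactants: 1 geraniol
Product: 2 (2R,3R)-2,3-epoxygeraniol
Conditions: Ti(OiPr)4 (5 mol%), D-(−)-diethyl tartrate (6 mol%), t-BuOOH, 4 Å molecular sieves, CH2Cl2, −20 °C
Reagents that add atoms: tert-butyl hydroperoxide, CC(C)(C)OO
Why: Sharpless asymmetric epoxidation: the allylic hydroxyl binds the titanium tartrate complex so that only the 2,3-alkene is oxidised, and D-(−)-tartrate delivers oxygen to the face that gives the (2R,3R)-epoxide, whose two centres become C6 and C7.

Step 2
Reactants: 2 (2R,3R)-2,3-epoxygeraniol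
Product: 3 (2S,3R)-2,3-epoxygeranyl iodide
Conditions: PPh3, I2, imidazole, CH2Cl2, 0 °C
Reagents that add atoms: iodine, II
Why: Appel-type iodination: the alkoxyphosphonium ion is displaced by iodide at the primary carbon, so the epoxide centres are untouched (the CIP label of the oxirane carbon next to CH2I becomes S without any change in space).

Step 3
Reactants: 4 methyl acetoacetate; 3 (2S,3R)-2,3-epoxygeranyl iodide
Product: 6 methyl (6R,7R)-6,7-epoxy-7,11-dimethyl-3-oxododec-10-enoate, via acetoacetate dianion 5 (not isolated)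
Conditions: NaH then n-BuLi, THF, 0 °C; add 3, 0 °C to rt; aq. NH4Cl
Reagents that add atoms: none
Why: Dianion γ-alkylation of a β-keto ester: the terminal carbanion of 5 is the more nucleophilic site and displaces the primary iodide, which is activated by the adjacent oxirane, faster than it opens the trisubstituted epoxide; no stereocentre is touched.

Step 4
Reactants: 6 methyl (6R,7R)-6,7-epoxy-7,11-dimethyl-3-oxododec-10-enoate
Product: 7 methyl (2Z,6R,7R)-6,7-epoxy-7,11-dimethyl-3-(trifluoromethylsulfonyloxy)dodeca-2,10-dienoate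
Conditions: KN(SiMe3)2, THF, −78 °C; PhNTf2, −78 to 0 °C
Reagents that add atoms: N-phenylbis(trifluoromethanesulfonimide), O=S(=O)(N(c1ccccc1)S(=O)(=O)C(F)(F)F)C(F)(F)F
Why: Enol triflate formation: the potassium enolate of the β-keto ester is held in the chelated Z form and O-sulfonylation preserves it, so the triflate is cis to the ester, which fixes the later trans relationship of C1 and C4.

Step 5
Reactants: 7 the Z enol triflate
Product: 8 methyl (2Z,6R,7R)-6,7-epoxy-7,11-dimethyl-3-[(trimethylsilyl)methyl]dodeca-2,10-dienoate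
Conditions: Me3SiCH2MgCl, Pd(PPh3)4 (5 mol%), THF, 0 °C to rt
Reagents that add atoms: (trimethylsilyl)methylmagnesium chloride, C[Si](C)(C)C[Mg]Cl
Why: Kumada coupling: oxidative addition of the electron-poor enol triflate and transmetalation of the weakly basic silylmethyl Grignard reagent proceed with retention of alkene geometry and leave ester and epoxide alone, giving the Z allylsilane.

Step 6
Reactants: 8 the allylsilane ester
Product: 9 (2Z,6R,7R)-6,7-epoxy-7,11-dimethyl-3-[(trimethylsilyl)methyl]dodeca-2,10-dien-1-ol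
Conditions: i-Bu2AlH (2.5 equiv), CH2Cl2, −78 °C; aq. potassium sodium tartrate
Reagents that add atoms: none
Why: Hydride reduction of the conjugated ester by i-Bu2AlH at −78 °C should give the allylic alcohol without 1,4-reduction, epoxide opening or loss of silicon.

Step 7
Reactants: 9 the allylic alcohol
Product: 11 (2Z,6R,7R)-1-chloro-6,7-epoxy-7,11-dimethyl-3-[(trimethylsilyl)methyl]dodeca-2,10-diene, via allylic mesylate 10 (not isolated)
Conditions: MsCl, 2,4,6-collidine, LiCl, DMF, 0 °C
Reagents that add atoms: lithium chloride, [Li+].[Cl-]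
Why: Chloride formation through the mesylate (SN2 at the primary allylic carbon under collidine buffering) avoids acid and free carbocations, so allylic transposition, protodesilylation and epoxide opening should not occur.

Step 8
Reactants: 12 methyl 4-hydroxy-3-iodobenzoate
Product: 13 methyl 3-iodo-4-(triisopropylsilyloxy)benzoate
Conditions: i-Pr3SiCl, imidazole, DMF, rt
Reagents that add atoms: chlorotriisopropylsilane, CC(C)[Si](Cl)(C(C)C)C(C)C
Why: Silyl ether formation: the bulky triisopropylsilyl group masks the acidic phenol for the organometallic, Lewis acid and acylation steps and is removable at the end by fluoride.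

Step 9
Reactants: 13 methyl 3-iodo-4-(triisopropylsilyloxy)benzoate; 11 the allylic chloride
Product: 15 methyl 3-{(2Z,6R,7R)-6,7-epoxy-7,11-dimethyl-3-[(trimethylsilyl)methyl]dodeca-2,10-dien-1-yl}-4-(triisopropylsilyloxy)benzoate, via arylmagnesium chloride 14 (not isolated)
Conditions: i-PrMgCl·LiCl, THF, −40 °C; then 11, Li2CuCl4 (3 mol%), THF, −30 to 0 °C
Reagents that add atoms: none
Why: Iodine–magnesium exchange followed by copper-catalysed allylic substitution: the ester-tolerant arylmagnesium 14 couples at the primary (α) carbon of the allylic chloride, because γ-attack would have to build a quaternary carbon, so the Z geometry and the epoxide are carried through.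

Step 10
Reactants: 15 the aryl epoxide
Product: 16 methyl 3-{(2Z,6S,7R)-6-bromo-7-hydroxy-7,11-dimethyl-3-[(trimethylsilyl)methyl]dodeca-2,10-dien-1-yl}-4-(triisopropylsilyloxy)benzoate
Conditions: Li2NiBr4, THF, 0 °C to rt
Reagents that add atoms: dilithium tetrabromonickelate Li2NiBr4, [Li+].[Li+].[Ni+2].[Br-].[Br-].[Br-].[Br-]
Why: Regioselective SN2 opening of the trisubstituted epoxide by bromide at the less hindered secondary carbon inverts C6 to S and leaves C7 as the tertiary alcohol anti to bromine, the arrangement needed for bromonium formation.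

Step 11
Reactants: 16 the (6S,7R)-bromohydrin
Product: 18 methyl 3-{[(1R,2S,3S)-3-bromo-2-methyl-6-methylidene-2-(4-methylpent-3-en-1-yl)cyclohexyl]methyl}-4-(triisopropylsilyloxy)benzoate, via bromonium ion 17 (not isolated)
Conditions: SnCl4 (2 equiv), 2,6-di-tert-butyl-4-methylpyridine, CH2Cl2, −78 to −40 °C
Reagents that add atoms: none
Why: Bromonium-ion initiated cation–olefin cyclization terminated by an allylsilane: ionisation of the tertiary hydroxyl is assisted by the anti bromine to give 17, the allylsilane carbon C2 attacks C7 anti to bromine through a chair in which Br, the C8 chain and the arylmethyl group are equatorial, and loss of silicon from the β-silyl cation places the alkene exocyclic, so the C6 configuration from step 10 is relayed to C7 (S) and C2 (R).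

Step 12
Reactants: 18 the cyclised methyl ester
Product: 19 3-{[(1R,2S,3S)-3-bromo-2-methyl-6-methylidene-2-(4-methylpent-3-en-1-yl)cyclohexyl]methyl}-4-(triisopropylsilyloxy)benzoic acid
Conditions: Me3SnOH, 1,2-dichloroethane, 80 °C; dilute aq. HCl wash
Reagents that add atoms: trimethyltin hydroxide, C[Sn](C)(C)O
Why: Ester hydrolysis by Me3SnOH under near-neutral conditions should cleave the unhindered methyl ester without touching the aryl silyl ether, the equatorial neopentyl-type bromide or the alkenes.

Step 13
Reactants: 20 3-hydroxy-3-methylbutan-2-one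
Product: 21 3,3-dimethoxy-2-methylbutan-2-ol
Conditions: HC(OMe)3, MeOH, p-TsOH (cat.), rt
Reagents that add atoms: trimethyl orthoformate, COC(OC)OC (methanol, CO, as co-solvent and carrier)
Why: Acid-catalysed ketalisation driven by the orthoformate as water scavenger converts the ketone into its dimethyl ketal and leaves the tertiary hydroxyl free.

Step 14
Reactants: 19 the benzoic acid; 21 3,3-dimethoxy-2-methylbutan-2-ol
Product: 24 3,3-dimethoxy-2-methylbutan-2-yl 3-{[(1R,2S,3S)-3-bromo-2-methyl-6-methylidene-2-(4-methylpent-3-en-1-yl)cyclohexyl]methyl}-4-(triisopropylsilyloxy)benzoate, via acid chloride 22 (not isolated), via lithium alkoxide 23 (not isolated)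
Conditions: 19, 1-chloro-N,N,2-trimethylprop-1-en-1-amine, CH2Cl2, 0 °C to rt; 21, n-BuLi, THF, −78 to 0 °C; combine, THF, −78 °C to rt
Reagents that add atoms: none
Why: Acylation of a tertiary lithium alkoxide by an acid chloride (made under neutral conditions from the chloroenamine) is the standard way to hindered tertiary-alkyl benzoates and is compatible with the base-stable ketal and the alkenes.

Step 15
Reactants: 24 the ketal ester
Product: 25 the (10R)-10,11-epoxide of 24 [side chain 2-[(2R)-3,3-dimethyloxiran-2-yl]ethyl]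
Conditions: D-fructose-derived ketone catalyst (30 mol%), KHSO5 (Oxone), K2CO3, Bu4NHSO4, MeCN/dimethoxymethane/aq. Na2B4O7 buffer, 0 °C
Reagents that add atoms: potassium peroxymonosulfate KHSO5, [K+].[O-]S(=O)(=O)OO
Why: Shi epoxidation: the chiral dioxirane epoxidises the electron-rich trisubstituted C10=C11 alkene faster than the hindered 1,1-disubstituted exocyclic methylene, the D-fructose-derived ketone gives the (10R)-epoxide through the spiro transition state, and the basic buffer preserves the ketal.

Step 16
Reactants: 25 the terminal epoxide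
Product: 26 3,3-dimethoxy-2-methylbutan-2-yl 3-{[(1R,2S,3S)-3-bromo-2-[(3R)-3-hydroxy-4-methylpent-4-en-1-yl]-2-methyl-6-methylidenecyclohexyl]methyl}-4-(triisopropylsilyloxy)benzoate
Conditions: Et2Al(TMP) [from 2,2,6,6-tetramethylpiperidine, n-BuLi, Et2AlCl], toluene, 0 °C
Reagents that add atoms: none
Why: Epoxide-to-allylic-alcohol isomerisation by an aluminium amide: aluminium binds the epoxide oxygen and the hindered amide removes a proton from the less hindered methyl group, giving the isopropenyl carbinol with retention at C10 (R), while the bulky base should not attack the tertiary ester.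

Step 17
Reactants: 26 the hydroxy ketal
Product: 29 16-membered keto lactone (2R,6S,7S,10E) carrying the arene carboxylate on O–C15, via cyclic mixed ketal 27 (not isolated), via cyclic allyl vinyl ether 28 (not isolated)
Conditions: 2,4-dinitrophenol (20 mol%), xylenes, 0.002 M, 125 °C, condensate returned through 4 Å molecular sieves
Reagents that add atoms: none
Why: Proposed new method: 2,4-dinitrophenol reversibly ionises the dimethyl ketal, the C10 allylic hydroxyl exchanges for one methoxy group within the molecule (27), loss of the second methanol gives the 14-membered allyl vinyl ether 28, and an irreversible chair [3,3]-sigmatropic shift forms C12–C13 while breaking C10–O; the closest known reaction is the intermolecular ketal Claisen rearrangement of isopropenyl carbinols with 3-hydroxy- or 3-chloro-2,2-dimethoxy-3-methylbutane, here proposed with the ketal tethered as an ester so that it closes a ring. The 16-membered ring is closed by a two-atom ring expansion of the transient 14-membered ring (C10–O–C14 is replaced by C10=C11–C12–C13–C14), a six-centre suprafacial closure in which only the last event is irreversible, so intermolecular ketals can revert under high dilution. No stereocentre is created: the C10 centre is erased, and its role is to place C9 equatorial in the chair, which, together with the 1,3-diaxial clash an axial C9 would suffer against the bulky C15 substituent on C14, should fix the E geometry of C10=C11 needed for the trans epoxide. The step needs ring closure over oligomerisation (0.002 M, removal of methanol), survival of the tertiary benzoate (its ionisation is disfavoured by the adjacent ketal or carbonyl carbon, and participation of its carbonyl in the oxocarbenium ion is expected to be reversible), and inertness of the exocyclic methylene, secondary bromide and aryl silyl ether toward a phenol-strength acid. The new C14 ketone and the intact C15 ester are exactly the functions that step 19 needs.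

Step 18
Reactants: 29 the 16-membered keto lactone
Product: 30 (14R)-hydroxy lactone
Conditions: (S)-Me-CBS oxazaborolidine (0.5 equiv), catecholborane, toluene, −78 °C; MeOH quench, neutral work-up, used at once
Reagents that add atoms: none
Why: Corey–Bakshi–Shibata reduction: the oxazaborolidine–borane complex binds the ketone away from the fully substituted C15 side and delivers hydride to one face, which with the (S)-catalyst should give the (14R)-alcohol; catecholborane at −78 °C should not hydroborate the alkenes.

Step 19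
Reactants: 30 the (14R)-hydroxy lactone
Product: 33 15-membered (2R,6S,7S,10E,14S)-macrolactone bearing the C15 tertiary bromide (aryl OTIPS), via secondary triflate 31 (not isolated), via dioxolanylium ion 32 (not isolated)
Conditions: Tf2O, pyridine, CH2Cl2, −40 °C; then Bu4NBr, −40 to 0 °C
Reagents that add atoms: tetrabutylammonium bromide, CCCC[N+](CCCC)(CCCC)CCCC.[Br-]
Why: Neighbouring-group participation (stereospecific 1,2-acyloxy shift): the benzoate carbonyl oxygen displaces the C14 triflate from the back in a five-membered transition state (inversion, giving 14S) to form 32, and bromide opens this ion at the tertiary C15, which carries the most positive charge and unlike C14 is not a hindered SN2 site, so the ring contracts from 16 to 15 members and the tertiary bromide is installed in the same operation.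

Step 20
Reactants: 33 the bromo macrolactone
Product: 34 O-triisopropylsilyl bromophycolide S
Conditions: enantiomeric (L-fructose-type) ketone catalyst (30 mol%), KHSO5 (Oxone), K2CO3, Bu4NHSO4, MeCN/dimethoxymethane/aq. buffer (pH 10.5), 0 °C
Reagents that add atoms: potassium peroxymonosulfate KHSO5, [K+].[O-]S(=O)(=O)OO
Why: Shi epoxidation: the trisubstituted E-C10=C11 alkene reacts ahead of the exocyclic methylene, and the enantiomer of the D-fructose-derived ketone (which gives R,R-epoxides from E-trisubstituted alkenes) should deliver oxygen to the face that gives the (10S,11S)-trans-epoxide under reagent control.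

Step 21
Reactants: 34 O-triisopropylsilyl bromophycolide S
Product: 35 bromophycolide S
Conditions: Bu4NF, AcOH (1:1), THF, 0 °C
Reagents that add atoms: none
Why: Fluoride-mediated desilylation: the aryl silyl ether is cleaved at 0 °C under acetic acid buffering, which keeps the medium near neutral so that the epoxide, the β-acyloxy tertiary bromide and the macrolactone should be untouched; no stereocentre is affected.

**Compound list**

1 | geraniol | CC(C)=CCC/C(C)=C/CO | starting material
2 | (2R,3R)-2,3-epoxygeraniol | OC[C@H]1O[C@]1(C)CCC=C(C)C | intermediate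
3 | (2S,3R)-2,3-epoxygeranyl iodide [CIP name (2S,3R)-2-(iodomethyl)-3-methyl-3-(4-methylpent-3-en-1-yl)oxirane] | IC[C@H]1O[C@]1(C)CCC=C(C)C | intermediate
4 | methyl acetoacetate | COC(=O)CC(C)=O | starting material
5 | methyl acetoacetate dianion (sodium lithium salt) | [CH2-]C(=O)[CH-]C(=O)OC.[Na+].[Li+] | intermediate
6 | methyl (6R,7R)-6,7-epoxy-7,11-dimethyl-3-oxododec-10-enoate | COC(=O)CC(=O)CC[C@H]1O[C@]1(C)CCC=C(C)C | intermediate
7 | methyl (2Z,6R,7R)-6,7-epoxy-7,11-dimethyl-3-(trifluoromethylsulfonyloxy)dodeca-2,10-dienoate | COC(=O)/C=C(\OS(=O)(=O)C(F)(F)F)CC[C@H]1O[C@]1(C)CCC=C(C)C | intermediate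
8 | methyl (2Z,6R,7R)-6,7-epoxy-7,11-dimethyl-3-[(trimethylsilyl)methyl]dodeca-2,10-dienoate | COC(=O)/C=C(\C[Si](C)(C)C)CC[C@H]1O[C@]1(C)CCC=C(C)C | intermediate
9 | (2Z,6R,7R)-6,7-epoxy-7,11-dimethyl-3-[(trimethylsilyl)methyl]dodeca-2,10-dien-1-ol | OC/C=C(\C[Si](C)(C)C)CC[C@H]1O[C@]1(C)CCC=C(C)C | intermediate
10 | methanesulfonate of 9 | CS(=O)(=O)OC/C=C(\C[Si](C)(C)C)CC[C@H]1O[C@]1(C)CCC=C(C)C | intermediate
11 | (2Z,6R,7R)-1-chloro-6,7-epoxy-7,11-dimethyl-3-[(trimethylsilyl)methyl]dodeca-2,10-diene | ClC/C=C(\C[Si](C)(C)C)CC[C@H]1O[C@]1(C)CCC=C(C)C | intermediate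
12 | methyl 4-hydroxy-3-iodobenzoate | COC(=O)c1ccc(O)c(I)c1 | starting material
13 | methyl 3-iodo-4-(triisopropylsilyloxy)benzoate | COC(=O)c1ccc(O[Si](C(C)C)(C(C)C)C(C)C)c(I)c1 | intermediate
14 | [5-(methoxycarbonyl)-2-(triisopropylsilyloxy)phenyl]magnesium chloride, LiCl complex | COC(=O)c1ccc(O[Si](C(C)C)(C(C)C)C(C)C)c([Mg]Cl)c1.[Li+].[Cl-] | intermediate
15 | methyl 3-{(2Z,6R,7R)-6,7-epoxy-7,11-dimethyl-3-[(trimethylsilyl)methyl]dodeca-2,10-dien-1-yl}-4-(triisopropylsilyloxy)benzoate | C[Si](C)(C)C/C(CC[C@H]1O[C@]1(C)CCC=C(C)C)=C\Cc1cc(C(=O)OC)ccc1O[Si](C(C)C)(C(C)C)C(C)C | intermediate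
16 | methyl 3-{(2Z,6S,7R)-6-bromo-7-hydroxy-7,11-dimethyl-3-[(trimethylsilyl)methyl]dodeca-2,10-dien-1-yl}-4-(triisopropylsilyloxy)benzoate | C[Si](C)(C)C/C(CC[C@H](Br)[C@](C)(O)CCC=C(C)C)=C\Cc1cc(C(=O)OC)ccc1O[Si](C(C)C)(C(C)C)C(C)C | intermediate
17 | C6–C7 bromonium ion from 16 | C[Si](C)(C)C/C(CC[C@@H]1[Br+][C@@]1(C)CCC=C(C)C)=C\Cc1cc(C(=O)OC)ccc1O[Si](C(C)C)(C(C)C)C(C)C | intermediate
18 | methyl 3-{[(1R,2S,3S)-3-bromo-2-methyl-6-methylidene-2-(4-methylpent-3-en-1-yl)cyclohexyl]methyl}-4-(triisopropylsilyloxy)benzoate (2R,6S,7S in chain numbering) | C=C1CC[C@H](Br)[C@@]([C@@H]1Cc1cc(C(=O)OC)ccc1O[Si](C(C)C)(C(C)C)C(C)C)(C)CCC=C(C)C | intermediate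
19 | the corresponding benzoic acid | C=C1CC[C@H](Br)[C@@]([C@@H]1Cc1cc(C(=O)O)ccc1O[Si](C(C)C)(C(C)C)C(C)C)(C)CCC=C(C)C | intermediate
20 | 3-hydroxy-3-methylbutan-2-one | CC(=O)C(C)(C)O | starting material
21 | 3,3-dimethoxy-2-methylbutan-2-ol | COC(C)(OC)C(C)(C)O | intermediate
22 | acid chloride of 19 | C=C1CC[C@H](Br)[C@@]([C@@H]1Cc1cc(C(=O)Cl)ccc1O[Si](C(C)C)(C(C)C)C(C)C)(C)CCC=C(C)C | intermediate
23 | lithium 3,3-dimethoxy-2-methylbutan-2-olate | COC(C)(OC)C(C)(C)[O-].[Li+] | intermediate
24 | 3,3-dimethoxy-2-methylbutan-2-yl ester of 19 | C=C1CC[C@H](Br)[C@@]([C@@H]1Cc1cc(C(=O)OC(C)(C)C(C)(OC)OC)ccc1O[Si](C(C)C)(C(C)C)C(C)C)(C)CCC=C(C)C | intermediate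
25 | (10R)-10,11-epoxide of 24 | C=C1CC[C@H](Br)[C@@]([C@@H]1Cc1cc(C(=O)OC(C)(C)C(C)(OC)OC)ccc1O[Si](C(C)C)(C(C)C)C(C)C)(C)CC[C@H]1OC1(C)C | intermediate
26 | (10R)-isopropenyl carbinol, key-step precursor | C=C1CC[C@H](Br)[C@@]([C@@H]1Cc1cc(C(=O)OC(C)(C)C(C)(OC)OC)ccc1O[Si](C(C)C)(C(C)C)C(C)C)(C)CC[C@@H](O)C(C)=C | intermediate
27 | 14-membered cyclic mixed ketal (C10–O–C14(OMe)(Me)–C15Me2–O–CO–Ar; C14 epimers) | C=C1CC[C@H](Br)[C@@]2(C)CC[C@H](C(C)=C)OC(C)(OC)C(C)(C)OC(=O)c3ccc(O[Si](C(C)C)(C(C)C)C(C)C)c(c3)C[C@H]12 | intermediate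
28 | 14-membered cyclic allyl vinyl ether (C10–O–C14(=CH2)–C15Me2–O–CO–Ar) | C=C1CC[C@H](Br)[C@@]2(C)CC[C@H](C(C)=C)OC(=C)C(C)(C)OC(=O)c3ccc(O[Si](C(C)C)(C(C)C)C(C)C)c(c3)C[C@H]12 | intermediate
29 | (2R,6S,7S,10E)-16-membered keto lactone: C14 ketone, arene carboxylate on the C15 oxygen, aryl OTIPS | C=C1CC[C@H](Br)[C@@]2(C)CC/C=C(\C)CCC(=O)C(C)(C)OC(=O)c3ccc(O[Si](C(C)C)(C(C)C)C(C)C)c(c3)C[C@H]12 | intermediate
30 | (14R)-alcohol of 29 | C=C1CC[C@H](Br)[C@@]2(C)CC/C=C(\C)CC[C@@H](O)C(C)(C)OC(=O)c3ccc(O[Si](C(C)C)(C(C)C)C(C)C)c(c3)C[C@H]12 | intermediate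
31 | C14 triflate of 30 | C=C1CC[C@H](Br)[C@@]2(C)CC/C=C(\C)CC[C@@H](OS(=O)(=O)C(F)(F)F)C(C)(C)OC(=O)c3ccc(O[Si](C(C)C)(C(C)C)C(C)C)c(c3)C[C@H]12 | intermediate
32 | 2-aryl-1,3-dioxolan-2-ylium triflate spanning C14 (S) and C15 | C=C1CC[C@H](Br)[C@@]2(C)CC/C=C(\C)CC[C@@H]3OC(=[O+]C3(C)C)c3ccc(O[Si](C(C)C)(C(C)C)C(C)C)c(c3)C[C@H]12.[O-]S(=O)(=O)C(F)(F)F | intermediate
33 | (2R,6S,7S,10E,14S)-15-membered macrolactone with C15 tertiary bromide, aryl OTIPS | C=C1CC[C@H](Br)[C@@]2(C)CC/C=C(\C)CC[C@@H](C(C)(C)Br)OC(=O)c3ccc(O[Si](C(C)C)(C(C)C)C(C)C)c(c3)C[C@H]12 | intermediate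
34 | O-triisopropylsilyl bromophycolide S | C=C1CC[C@H](Br)[C@@]2(C)CC[C@@H]3O[C@@]3(C)CC[C@@H](C(C)(C)Br)OC(=O)c3ccc(O[Si](C(C)C)(C(C)C)C(C)C)c(c3)C[C@H]12 | intermediate
35 | bromophycolide S | C=C1CC[C@H](Br)[C@@]2(C)CC[C@@H]3O[C@@]3(C)CC[C@@H](C(C)(C)Br)OC(=O)c3ccc(O)c(c3)C[C@H]12 | target

**Totals**

Total step count: 21. Longest linear sequence: 19 steps (1–7, 9–12, 14–21, from geraniol); steps 8 and 13 are side branches.

**Steps most likely to fail, with fallbacks**

Step 17 (proposed new method). What may go wrong: intermolecular ketal exchange outruns closure of the 14-membered ring and gives oligomers, or the tertiary benzoate is transferred to methanol or to the C10 hydroxyl through the orthoester manifold. The fallback forms C12–C13 intermolecularly and closes the ring at the ester, using known chemistry throughout. It sets out from acid 19. Shi epoxidation as in step 15 gives the (10R)-epoxy acid F1, and aluminium amide isomerisation as in step 16 gives the allylic alcohol acid F2. 3-Bromo-3-methylbutan-2-one and trimethyl orthoformate give 3-bromo-2,2-dimethoxy-3-methylbutane F3. Intermolecular ketal Claisen rearrangement of F2 with excess F3 (2,4-dinitrophenol cat., toluene, 110 °C) gives the E-configured α-bromo ketone acid F4. Corey–Bakshi–Shibata reduction with (R)-Me-CBS and excess catecholborane gives the (14S)-bromohydrin acid F5. Shiina macrolactonization at the secondary hydroxyl (2-methyl-6-nitrobenzoic anhydride, DMAP, CH2Cl2, high dilution, rt) comes back to the route at 33.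

Step 11. What may go wrong: the silyl group is lost by protodesilylation before the tertiary alcohol ionises, or the cation eliminates instead of cyclising. The fallback builds the ring with a β-keto ester as terminator before the arene is attached. It sets out from β-keto ester 6. Li2NiBr4 gives the (6S,7R)-bromohydrin keto ester F6, and SnCl4 (CH2Cl2, −78 to 0 °C) closes the ring onto the enol to give the cyclic β-keto ester F7. Methyl 4-hydroxy-3-methylbenzoate is silylated to methyl 3-methyl-4-(triisopropylsilyloxy)benzoate F8 and brominated (NBS, AIBN) to the benzylic bromide F9. C-Alkylation of F7 with F9 (K2CO3, acetone) gives the benzylated β-keto ester F10. Krapcho demethoxycarbonylation (LiCl, wet DMSO, 130 °C) gives the 2-benzyl ketone F11, in which C2 should equilibrate to the equatorial arrangement. Wittig methylenation (Ph3P=CH2, THF) comes back to the route at 18.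

Step 19. What may go wrong: the benzoate migrates before the triflate forms, or bromide opens the dioxolanylium ion at C14; either erodes the C14 configuration or the regiochemistry. The fallback separates acyl migration from substitution. It sets out from ketone 29. Reduction with the enantiomeric (R)-Me-CBS catalyst gives the (14S)-alcohol F12. Base-mediated 1,2-acyl migration (DBU, CH2Cl2, rt) contracts the ring to the (14S)-secondary benzoate with a free tertiary C15 hydroxyl F13. 1-Bromo-N,N,2-trimethylprop-1-en-1-amine (CH2Cl2, 0 °C) converts the tertiary alcohol into the bromide with retention at C14, because the C14–O bond is never broken, and comes back to the route at 33.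

**Further compounds**

F1 | step 17 | (10R)-epoxy acid from 19 | C=C1CC[C@H](Br)[C@@]([C@@H]1Cc1cc(C(=O)O)ccc1O[Si](C(C)C)(C(C)C)C(C)C)(C)CC[C@H]1OC1(C)C
F2 | step 17 | (10R)-isopropenyl carbinol acid | C=C1CC[C@H](Br)[C@@]([C@@H]1Cc1cc(C(=O)O)ccc1O[Si](C(C)C)(C(C)C)C(C)C)(C)CC[C@@H](O)C(C)=C
F3 | step 17 | 3-bromo-2,2-dimethoxy-3-methylbutane | COC(C)(OC)C(C)(C)Br
F4 | step 17 | (10E)-α-bromo ketone acid | C=C1CC[C@H](Br)[C@@]([C@@H]1Cc1cc(C(=O)O)ccc1O[Si](C(C)C)(C(C)C)C(C)C)(C)CC/C=C(\C)CCC(=O)C(C)(C)Br
F5 | step 17 | (10E,14S)-bromohydrin seco acid | C=C1CC[C@H](Br)[C@@]([C@@H]1Cc1cc(C(=O)O)ccc1O[Si](C(C)C)(C(C)C)C(C)C)(C)CC/C=C(\C)CC[C@H](O)C(C)(C)Br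
F6 | step 11 | methyl (6S,7R)-6-bromo-7-hydroxy-7,11-dimethyl-3-oxododec-10-enoate | COC(=O)CC(=O)CC[C@H](Br)[C@](C)(O)CCC=C(C)C
F7 | step 11 | methyl (3S,2S-ring numbering as in 18)-3-bromo-2-methyl-2-(4-methylpent-3-en-1-yl)-6-oxocyclohexane-1-carboxylate (C1 epimerisable) | COC(=O)C1C(=O)CC[C@H](Br)[C@@]1(C)CCC=C(C)C
F8 | step 11 | methyl 3-methyl-4-(triisopropylsilyloxy)benzoate | COC(=O)c1ccc(O[Si](C(C)C)(C(C)C)C(C)C)c(C)c1
F9 | step 11 | methyl 3-(bromomethyl)-4-(triisopropylsilyloxy)benzoate | COC(=O)c1ccc(O[Si](C(C)C)(C(C)C)C(C)C)c(CBr)c1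
F10 | step 11 | C-benzylated cyclic β-keto ester (quaternary centre unassigned) | COC(=O)C1(Cc2cc(C(=O)OC)ccc2O[Si](C(C)C)(C(C)C)C(C)C)C(=O)CC[C@H](Br)[C@@]1(C)CCC=C(C)C
F11 | step 11 | 2-benzyl ketone, the C3 ketone analogue of 18 | O=C1CC[C@H](Br)[C@@]([C@@H]1Cc1cc(C(=O)OC)ccc1O[Si](C(C)C)(C(C)C)C(C)C)(C)CCC=C(C)C
F12 | step 19 | (14S)-alcohol of 29 | C=C1CC[C@H](Br)[C@@]2(C)CC/C=C(\C)CC[C@H](O)C(C)(C)OC(=O)c3ccc(O[Si](C(C)C)(C(C)C)C(C)C)c(c3)C[C@H]12
F13 | step 19 | (14S)-15-membered secondary benzoate with free C15 hydroxyl | C=C1CC[C@H](Br)[C@@]2(C)CC/C=C(\C)CC[C@@H](C(C)(C)O)OC(=O)c3ccc(O[Si](C(C)C)(C(C)C)C(C)C)c(c3)C[C@H]12
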